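The step Z → L leaves the sum Z + L unchanged, so I followed one number: N, the fraction L/(Z + L) at the time of reading. Z is the intermediate here, and while N stays small, L is a first-order correction to Z. Product made at a steady pace has a mean age of half the time t, so I let N grow in proportion to t.

| setting | Wednesday's | epsilon | eta |
|---|---|---|---|
| X | 0.51 M | 0.46 M | 0.30 M |
| D | 0.23 M | 0.230 M | 0.0800 M |
| remark | run made earlier |  |  |
| time |  | 4.0 min | 12 min |

- Wednesday's (time / min: Z / %, L / %, X / %): 0.200: 4, 0, 93; 0.333: 4, 2, 92; 0.417: 6, 0, 91; 0.667: 8, 0, 83; 1.00: 18, 0, 79; 1.50: 22, 2, 74; 2.50: 30, 1, 55

(standard deviation of a reading: 2 percentage points)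

- which one finishes higher in share of Z in all that became Z or L ("neither" within 2 percentage points) (epsilon / eta / neither)
- share of Z in all that became Z or L, epsilon
- share of Z in all that became Z or L, eta

- reactions considered so far: X -> Z; X + D -> E; Z -> L
- no earlier run changes the charge of D; that part of a forecast is a guess

Wednesday's last reading showed L 1% and Z 30%, so its number at 2.50 min was N_W = 0.0323. Scaled by time, I reckoned N = 0.0516 for epsilon at 4.0 min, a share of Z of 94.8%. For eta at 12 min I reckoned N = 0.155, a share of 84.5%.

Was one number enough? For the values, no: the L reading of 1% carries a scatter of 2 percentage points, so both shares were soft. The charge of D stayed a guess, too. For the order, I judged it enough. Under this scaling the ratio of the two N is the ratio of times, 3.00, for any L reading above zero, and my reckoned gap of 10 points stood against a margin of 2 points. I chose epsilon.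

The forecast also chose epsilon, with 91% for epsilon and 74% for eta, on this ground: “The longer time dominates, and the D effect is small.”

The flask gave 95.3% for epsilon and 84.5% for eta, so epsilon finished higher.

    X → Z (k = 0.00290 s⁻¹)
    X + D → E (k = 0.00460 M⁻¹ s⁻¹)
    Z → L (k = 3.50 × 10⁻⁴ s⁻¹)

The difference in time was the main reason for the gap: with that difference taken away, eta's share stood at 95.4% instead of 84.5%. The charge of D was not the reason. The shortfalls from complete Z were 4.70% in epsilon and 15.5% in eta, a ratio of 3.30 where my scaling had given 3.00.

For epsilon read later, at 15 min, the same scaling gave N = 0.194, so a share of 80.6%. The computed share of that flask was 79.6%.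

(The earlier runs and the new flask stem from a simulated flask on assumed constants.)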